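**Retrosynthetic overview**

1. Target 8 ⇐ bis(tert-butyl ether) 7 (acidolysis) ⇐ hydroxyquinone 6 (O-acetylation) ⇐ 2,5-diarylquinone 4 (epoxidation/isomerisation brings in the C2 oxygen).
2. Key disconnection: the C6–aryl bond (quinone ring numbered C1=O, C2–OAc, C3–aryl, C4=O, C5–H, C6–aryl) ⇒ aryl quinone 3 + arylboronic acid 2, joined by an oxidative radical C–H arylation at the quinone oxidation level; 3 ⇐ 1 + 2 in the same way.
3. Enabling feature: the two aryl rings sit para on the quinone ring (C3 and C6) and C6 is a quinone CH. With the C2 oxygen still absent, the C3 aryl is through-conjugated with C1=O (aryl–C3=C2–C1=O), so C6, the β-carbon of the other enone C4(=O)–C5=C6, is the preferred radical acceptor.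
4. Coupling product 4 is C2h-symmetric: its two aryl–quinone bonds and its two CH groups are interchanged by the twofold axis, so the single oxygenation that follows can give only the target's substitution pattern.
5. Ring order: no ring is constructed; the quinone ring comes from 1 and both benzene rings from 2.

Key step: step 2

Remark: the target has no stereocentre; the only stereo elements on the route are the two epoxide carbons of the transient, racemic, cis-fused intermediate 5, which are erased within the same step. Locants C1–C6 in the Why lines are those of the target's quinone ring given above.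

**Route**

Step 1
Reactants: 1 1,4-benzoquinone (2 equiv); 2 (4-tert-butoxyphenyl)boronic acid
Product: 3 2-(4-tert-butoxyphenyl)-1,4-benzoquinone
Conditions: AgNO3 (20 mol%), K2S2O8 (3 equiv), CH2Cl2/H2O (1:1), rt
Reagents that add atoms: none
Why: Silver-catalysed persulfate C–H arylation of a quinone with an arylboronic acid (Minisci-type radical addition and re-oxidation); all four CH positions of 1 are equivalent, the excess of 1 limits a second arylation, and the aryl tert-butyl ether should survive the mildly acidic two-phase medium.

Step 2
Reactants: 3 2-(4-tert-butoxyphenyl)-1,4-benzoquinone; 2 (4-tert-butoxyphenyl)boronic acid (1.5–2 equiv)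
Product: 4 2,5-bis(4-tert-butoxyphenyl)-1,4-benzoquinone
Conditions: AgNO3 (20 mol%), K2S2O8 (3 equiv), CH2Cl2/H2O (1:1), rt; second charge of 2, AgNO3 and K2S2O8 if 3 remains
Reagents that add atoms: none
Why: Ag(I) is oxidised by persulfate to Ag(II)/sulfate radical anion, which converts 2 into the 4-tert-butoxyphenyl σ-radical; this adds to C6 of 3 and the adduct radical is oxidised and deprotonated back to the quinone, so the C–C bond is made from a C–H bond with no halide and no change of oxidation level. The reaction type is the silver/persulfate radical C–H arylation of quinones with arylboronic acids, and its regiochemical model is the Meerwein arylation of monoarylquinones, which gives 2,5-diarylquinones. No ring is closed and no stereocentre is formed. The step needs attack at C6 rather than at C5 or C2: the C3 aryl is through-conjugated with C1=O, which lowers the acceptor character of C5 (β to C1=O), whereas C6 is β to C4=O, which is only cross-conjugated with the aryl, and attack there leaves the aryl–C3=C2–C1=O conjugation intact in the adduct radical; C2 is shielded by the flanking aryl. Over-arylation should be slow because each remaining CH of 4 is flanked by an aryl group and 4 is a poorer acceptor than 3. The product is C2h-symmetric, so the later oxygenation has only one possible constitutional outcome.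

Step 3
Reactants: 4 2,5-bis(4-tert-butoxyphenyl)-1,4-benzoquinone
Product: 6 2,5-bis(4-tert-butoxyphenyl)-3-hydroxy-1,4-benzoquinone, via racemic cis-epoxide 5 (not isolated)
Conditions: t-BuOOH (in decane, 1.1 equiv), DBU (2.2 equiv), CH2Cl2, 0 °C → rt; 1 M HCl work-up
Reagents that add atoms: tert-butyl hydroperoxide, CC(C)(C)OO
Why: Weitz–Scheffer-type nucleophilic epoxidation of the enedione (the peroxide anion adds to the CH carbon C2 and the enolate closes on O–O to the necessarily cis-fused epoxide 5) followed by the base-induced epoxy ketone-to-enol isomerisation known for quinone epoxides, which opens the benzylic C3–O bond and leaves the hydroxyl on C2; the resulting vinylogous carboxylate should resist further epoxidation.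

Step 4
Reactants: 6 2,5-bis(4-tert-butoxyphenyl)-3-hydroxy-1,4-benzoquinone
Product: 7 2,5-bis(4-tert-butoxyphenyl)-3,6-dioxocyclohexa-1,4-dien-1-yl acetate
Conditions: Ac2O (1.5 equiv), pyridine (2 equiv), DMAP (5 mol%), CH2Cl2, 0 °C; cold dilute HCl wash
Reagents that add atoms: acetic anhydride, CC(=O)OC(C)=O
Why: Standard O-acylation of the acidic enol hydroxyl of a hydroxyquinone (a vinylogous carboxylic acid); it is the only free OH, and the aryl tert-butyl ethers are inert.

Step 5
Reactants: 7 2,5-bis(4-tert-butoxyphenyl)-3,6-dioxocyclohexa-1,4-dien-1-yl acetate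
Product: 8 Neonambiquinone A
Conditions: TFA/CH2Cl2 (1:4), 0 °C → rt, N2 sweep
Reagents that add atoms: none
Why: Acid-catalysed E1 cleavage of the two aryl tert-butyl ethers with loss of 2-methylpropene under anhydrous, non-nucleophilic conditions, which the quinone and its enol acetate should tolerate.

**Compound list**

1 | 1,4-benzoquinone | O=C1C=CC(=O)C=C1 | starting material
2 | (4-tert-butoxyphenyl)boronic acid | CC(C)(C)Oc1ccc(cc1)B(O)O | starting material
3 | 2-(4-tert-butoxyphenyl)-1,4-benzoquinone | CC(C)(C)Oc1ccc(cc1)C1=CC(=O)C=CC1=O | intermediate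
4 | 2,5-bis(4-tert-butoxyphenyl)-1,4-benzoquinone | CC(C)(C)Oc1ccc(cc1)C1=CC(=O)C(=CC1=O)c1ccc(OC(C)(C)C)cc1 | intermediate
5 | 1,4-bis(4-tert-butoxyphenyl)-7-oxabicyclo[4.1.0]hept-3-ene-2,5-dione (racemic, cis-fused epoxide; one enantiomer drawn) | O=C1C=C(c2ccc(OC(C)(C)C)cc2)C(=O)[C@H]3O[C@@]13c1ccc(OC(C)(C)C)cc1 | intermediate
6 | 2,5-bis(4-tert-butoxyphenyl)-3-hydroxy-1,4-benzoquinone | CC(C)(C)Oc1ccc(cc1)C1=C(O)C(=O)C(=CC1=O)c1ccc(OC(C)(C)C)cc1 | intermediate
7 | 2,5-bis(4-tert-butoxyphenyl)-3,6-dioxocyclohexa-1,4-dien-1-yl acetate | CC(=O)OC1=C(c2ccc(OC(C)(C)C)cc2)C(=O)C=C(c2ccc(OC(C)(C)C)cc2)C1=O | intermediate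
8 | Neonambiquinone A, 2,5-bis(4-hydroxyphenyl)-3,6-dioxocyclohexa-1,4-dien-1-yl acetate | CC(=O)OC1=C(c2ccc(O)cc2)C(=O)C=C(c2ccc(O)cc2)C1=O | target

**Step count and risks**

Total step count: 5. Longest linear sequence: 5 steps (1 and 2 to 8).

Steps most likely to fail:

1. Step 2. The second radical arylation may be poorly regioselective (attack at the CH meta to the first aryl) or may run on to a third arylation. Fallback, setting out from 2 and coming back at 4: commercial 1,4-dibromo-2,5-dimethoxybenzene F1 is coupled twice with 2 by Suzuki–Miyaura reaction (Pd(PPh3)4, K2CO3, dioxane/H2O, 90 °C) to 2,5-bis(4-tert-butoxyphenyl)-1,4-dimethoxybenzene F2. Oxidative demethylation of the central ring with ceric ammonium nitrate (MeCN/H2O, 0 °C) should then give 4, with the para relationship of the aryl groups fixed by the bromine positions.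

2. Step 3. Over-oxidation (a second epoxidation, or peroxide-induced cleavage of the hydroxyquinone ring) or incomplete epoxide-to-enol isomerisation may occur. Fallback, setting out from 4 and coming back at 6: conjugate addition of pyrrolidine under air (EtOH/CH2Cl2, rt; amine addition followed by aerial re-oxidation of the aminohydroquinone) should give 2,5-bis(4-tert-butoxyphenyl)-3-(pyrrolidin-1-yl)-1,4-benzoquinone F3. Hydrolysis of this vinylogous amide (2 M NaOH, EtOH/H2O, 60 °C, then cold 1 M HCl) should return 6 with the tert-butyl ethers untouched.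

3. Step 5. The quinone enol acetate may be lost or transferred to a phenol during acidolysis, and the liberated phenols may be ring-alkylated by the tert-butyl cation. Fallback, setting out from 6 and coming back at 8: the tert-butyl ethers are removed first (TFA/CH2Cl2, 0 °C → rt) to give 2-hydroxy-3,6-bis(4-hydroxyphenyl)-1,4-benzoquinone F4. The vinylogous-acid hydroxyl, far more acidic than the phenols, is then deprotonated selectively with one equivalent of i-Pr2NEt and acetylated with one equivalent of Ac2O (THF, −40 °C), which should give 8 directly.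

**Further compounds**

F1 | step 2 | 1,4-dibromo-2,5-dimethoxybenzene | COc1cc(Br)c(OC)cc1Br
F2 | step 2 | 2,5-bis(4-tert-butoxyphenyl)-1,4-dimethoxybenzene | COc1cc(-c2ccc(OC(C)(C)C)cc2)c(OC)cc1-c1ccc(OC(C)(C)C)cc1
F3 | step 3 | 2,5-bis(4-tert-butoxyphenyl)-3-(pyrrolidin-1-yl)-1,4-benzoquinone | CC(C)(C)Oc1ccc(cc1)C1=C(N2CCCC2)C(=O)C(=CC1=O)c1ccc(OC(C)(C)C)cc1
F4 | step 5 | 2-hydroxy-3,6-bis(4-hydroxyphenyl)-1,4-benzoquinone | O=C1C(O)=C(c2ccc(O)cc2)C(=O)C=C1c1ccc(O)cc1
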